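**Plan**
Retrosynthesis: the C8–C9 bond of ring B is cut last; before it the C12–C13 bond with the butenolide (ene-type alkene–alkyne coupling), C10–C9 ([3,3] shift), C4–CH3, C10=C20 (Wittig) and C5–C6 (enolate alkylation), back to methyl 3-oxocyclohex-1-ene-1-carboxylate.
Forward: ring A is bought; the silylbutynyl arm goes onto C5, C20 onto C10 and methyl onto C4; a Claisen shift makes quaternary C10 (formyl + allyl); a ruthenium ene coupling builds the butenolide and moves the alkene to C9=C11; ring B closes last.
Enabling feature: a 1,7-enyne across ring A, made of the terminal alkyne C8≡C17 on the C5 arm and the C9=C11 alkene on quaternary C10, the two arms trans-diequatorial; a palladium hydride stitches it into the methylenecyclohexane ring B.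
Stereochemistry: C4–H from ligand-controlled copper hydride reduction, then C5 (trans alkylation), then quaternary C4 (methylation anti to the C5 arm), then C10 (allyl delivered anti to the axial ester), then C9 (chair transition state of the ring closure).

Key step: step 7

Remark: atoms are named by labdane numbering (ring A = C1–C5, C10; ring B = C5–C10; C19 = ester carbon, C20 = formyl carbon, C17 = exocyclic methylene carbon); the ligand antipode in step 1 is assumed to be the one that gives the (1R) ester, otherwise its enantiomer is used.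

Step 1
Reactants: 1 methyl 3-oxocyclohex-1-ene-1-carboxylate; 2 (4-iodobut-1-yn-1-yl)trimethylsilane
Product: 4 methyl (1R,2S)-3-oxo-2-[4-(trimethylsilyl)but-3-yn-1-yl]cyclohexane-1-carboxylate, via silyl enol ether 3 (not isolated)
Conditions: Cu(OAc)2·H2O (3 mol%), (R)-DTBM-SEGPHOS (3 mol%), PhMe2SiH, toluene, 0 °C; then 2, Bu4N[Ph3SiF2], THF–DMPU, 0 °C to rt
Reagents that add atoms: dimethyl(phenyl)silane, C[SiH](C)c1ccccc1 (hydride to C4 of 4; its silyl group is held only in 3)
Why: Copper hydride asymmetric 1,4-reduction delivers hydride to C4 under ligand control and gives the regiodefined silyl enol ether, whose fluoride-released enolate should be alkylated at C5 anti to the adjacent ester, the 2,3-trans isomer also being the thermodynamic one.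

Step 2
Reactants: 4 methyl (1R,2S)-3-oxo-2-[4-(trimethylsilyl)but-3-yn-1-yl]cyclohexane-1-carboxylate
Product: 5 methyl (1R,2S)-3-(methoxymethylidene)-2-[4-(trimethylsilyl)but-3-yn-1-yl]cyclohexane-1-carboxylate (E/Z mixture)
Conditions: Ph3P(CH2OMe)Cl, KN(SiMe3)2, THF, 0 °C to rt
Reagents that add atoms: (methoxymethyl)triphenylphosphonium chloride, COC[P+](c1ccccc1)(c1ccccc1)c1ccccc1.[Cl-]
Why: Wittig methoxymethylenation installs C20 as an enol ether, which masks the aldehyde and removes the acidity of C5–H so that C5 is fixed; the alkene geometry is irrelevant because it equilibrates in step 4.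

Step 3
Reactants: 5 methyl (1R,2S)-3-(methoxymethylidene)-2-[4-(trimethylsilyl)but-3-yn-1-yl]cyclohexane-1-carboxylate
Product: 6 methyl (1S,2R)-3-(methoxymethylidene)-1-methyl-2-[4-(trimethylsilyl)but-3-yn-1-yl]cyclohexane-1-carboxylate
Conditions: LiN(iPr)2, THF, −78 °C; MeI, −78 to 0 °C
Reagents that add atoms: iodomethane, CI
Why: Ester enolate C-methylation: the C5 arm, flanked by the exocyclic enolate at C4 and the exocyclic enol ether at C10, is pushed axial by allylic 1,3-strain and shields one face, so MeI should enter trans to it and leave the ester cis to the C5 arm (1S quaternary centre).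

Step 4
Reactants: 6 methyl (1S,2R)-3-(methoxymethylidene)-1-methyl-2-[4-(trimethylsilyl)but-3-yn-1-yl]cyclohexane-1-carboxylate; 7 prop-2-en-1-ol
Product: 10 methyl (1S,2R,3S)-3-formyl-1-methyl-3-(prop-2-en-1-yl)-2-[4-(trimethylsilyl)but-3-yn-1-yl]cyclohexane-1-carboxylate, via mixed acetal 8 (not isolated), via allyl enol ether 9 (not isolated)
Conditions: 7 (10 equiv), EtCO2H (cat.), xylene, 140 °C, sealed tube
Reagents that add atoms: none
Why: Acid-catalysed acetal exchange and loss of methanol give the allyl enol ether, whose aliphatic Claisen rearrangement through a chair transition state should deliver the allyl group to the equatorial face of C10, anti to the axial C4 ester (ring A chair with the C5 arm equatorial), so that the formyl group ends axial and cis to the ester (3S).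

Step 5
Reactants: 10 methyl (1S,2R,3S)-3-formyl-1-methyl-3-(prop-2-en-1-yl)-2-[4-(trimethylsilyl)but-3-yn-1-yl]cyclohexane-1-carboxylate; 11 ethyl 4-hydroxybut-2-ynoate
Product: 13 methyl (1S,2R,3S)-3-formyl-1-methyl-3-[(1E)-3-(2-oxo-2,5-dihydrofuran-3-yl)prop-1-en-1-yl]-2-[4-(trimethylsilyl)but-3-yn-1-yl]cyclohexane-1-carboxylate, via hydroxy dienoate 12 (not isolated)
Conditions: [CpRu(MeCN)3]PF6 (10 mol%), acetone, rt; then CSA (cat.), CH2Cl2, rt
Reagents that add atoms: none
Why: Ruthenium-catalysed Alder-ene-type alkene–alkyne coupling: a ruthenacyclopentene from the terminal C11=C12 alkene and the ynoate forms the C12–C13 bond at the ester α-carbon, β-hydride elimination of a C9–H moves the alkene to C9=C11 (E), and the cis-disposed CH2OH and CO2Et lactonise to the butenolide, while the silyl cap keeps the substrate's own alkyne from competing.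

Step 6
Reactants: 13 methyl (1S,2R,3S)-3-formyl-1-methyl-3-[(1E)-3-(2-oxo-2,5-dihydrofuran-3-yl)prop-1-en-1-yl]-2-[4-(trimethylsilyl)but-3-yn-1-yl]cyclohexane-1-carboxylate
Product: 14 methyl (1S,2R,3S)-2-(but-3-yn-1-yl)-3-formyl-1-methyl-3-[(1E)-3-(2-oxo-2,5-dihydrofuran-3-yl)prop-1-en-1-yl]cyclohexane-1-carboxylate
Conditions: Bu4NF, AcOH, THF, 0 °C
Reagents that add atoms: none
Why: Fluoride-induced protodesilylation of the alkynylsilane, buffered with acetic acid so that the butenolide and the formyl group are not exposed to base.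

Step 7
Reactants: 14 methyl (1S,2R,3S)-2-(but-3-yn-1-yl)-3-formyl-1-methyl-3-[(1E)-3-(2-oxo-2,5-dihydrofuran-3-yl)prop-1-en-1-yl]cyclohexane-1-carboxylate
Product: 15 methyl (1S,4aS,5S,8aR)-4a-formyl-1-methyl-6-methylidene-5-[2-(2-oxo-2,5-dihydrofuran-3-yl)ethyl]decahydronaphthalene-1-carboxylate
Conditions: Pd2(dba)3·CHCl3 (2.5 mol%), P(o-tol)3 (5 mol%), AcOH (2 equiv), Et3SiH (5 equiv), toluene, rt to 50 °C
Reagents that add atoms: none
Why: HPd(OAc), formed from zerovalent palladium and AcOH, adds across the terminal alkyne with palladium on C8 and hydrogen on C17, the vinylpalladium inserts the C9=C11 alkene to make the C8–C9 bond, and Et3SiH turns the C11 alkylpalladium acetate into an alkylpalladium hydride that reductively eliminates C11–H and returns zerovalent palladium. The closest known reaction type is the palladium hydride reductive cyclization of 1,6- and 1,7-enynes to alkylidenecycloalkanes. Ring B closes in the 6-exo-trig mode (syn carbopalladation, C11 left outside the ring). C9 is set by a chair transition state resembling the trans-decalin, in which the equatorial C5 and C10 arms on ring A place the C11 chain equatorial and away from the axial formyl group, which should give 9S with H9 anti to the formyl group. The step needs hydropalladation of the alkyne in preference to the butenolide and the formyl group, palladium on the inner alkyne carbon, and hydride capture ahead of β-hydride elimination toward C12; the unhindered terminal alkyne, the reversibility of hydropalladation (only the C8-palladated isomer can cyclize) and excess silane should secure these. The exocyclic methylene arises directly from the alkyne terminus, so no alkene position has to be controlled.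

**Compound list**
1 | methyl 3-oxocyclohex-1-ene-1-carboxylate | COC(=O)C1=CC(=O)CCC1 | starting material
2 | (4-iodobut-1-yn-1-yl)trimethylsilane | C[Si](C)(C)C#CCCI | starting material
3 | methyl (1R)-3-{[dimethyl(phenyl)silyl]oxy}cyclohex-2-ene-1-carboxylate | COC(=O)[C@@H]1CCCC(O[Si](C)(C)c2ccccc2)=C1 | intermediate
4 | methyl (1R,2S)-3-oxo-2-[4-(trimethylsilyl)but-3-yn-1-yl]cyclohexane-1-carboxylate | COC(=O)[C@@H]1CCCC(=O)[C@H]1CCC#C[Si](C)(C)C | intermediate
5 | methyl (1R,2S)-3-(methoxymethylidene)-2-[4-(trimethylsilyl)but-3-yn-1-yl]cyclohexane-1-carboxylate (E/Z mixture) | COC(=O)[C@@H]1CCCC(=COC)[C@H]1CCC#C[Si](C)(C)C | intermediate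
6 | methyl (1S,2R)-3-(methoxymethylidene)-1-methyl-2-[4-(trimethylsilyl)but-3-yn-1-yl]cyclohexane-1-carboxylate | COC(=O)[C@@]1(C)CCCC(=COC)[C@H]1CCC#C[Si](C)(C)C | intermediate
7 | prop-2-en-1-ol | C=CCO | starting material
8 | methyl (1S,2R)-3-[methoxy(prop-2-en-1-yloxy)methyl]-1-methyl-2-[4-(trimethylsilyl)but-3-yn-1-yl]cyclohexane-1-carboxylate (diastereomer mixture at C3 and the acetal carbon) | COC(=O)[C@@]1(C)CCCC(C(OC)OCC=C)[C@H]1CCC#C[Si](C)(C)C | intermediate
9 | methyl (1S,2R)-1-methyl-3-[(prop-2-en-1-yloxy)methylidene]-2-[4-(trimethylsilyl)but-3-yn-1-yl]cyclohexane-1-carboxylate | COC(=O)[C@@]1(C)CCCC(=COCC=C)[C@H]1CCC#C[Si](C)(C)C | intermediate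
10 | methyl (1S,2R,3S)-3-formyl-1-methyl-3-(prop-2-en-1-yl)-2-[4-(trimethylsilyl)but-3-yn-1-yl]cyclohexane-1-carboxylate | COC(=O)[C@@]1(C)CCC[C@](C=O)(CC=C)[C@H]1CCC#C[Si](C)(C)C | intermediate
11 | ethyl 4-hydroxybut-2-ynoate | CCOC(=O)C#CCO | starting material
12 | ethyl (2Z)-2-[(2E)-3-{(1S,2R,3S)-1-formyl-3-(methoxycarbonyl)-3-methyl-2-[4-(trimethylsilyl)but-3-yn-1-yl]cyclohexyl}prop-2-en-1-yl]-4-hydroxybut-2-enoate | COC(=O)[C@@]1(C)CCC[C@](C=O)(/C=C/CC(=C/CO)/C(=O)OCC)[C@H]1CCC#C[Si](C)(C)C | intermediate
13 | methyl (1S,2R,3S)-3-formyl-1-methyl-3-[(1E)-3-(2-oxo-2,5-dihydrofuran-3-yl)prop-1-en-1-yl]-2-[4-(trimethylsilyl)but-3-yn-1-yl]cyclohexane-1-carboxylate | COC(=O)[C@@]1(C)CCC[C@](C=O)(/C=C/CC2=CCOC2=O)[C@H]1CCC#C[Si](C)(C)C | intermediate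
14 | methyl (1S,2R,3S)-2-(but-3-yn-1-yl)-3-formyl-1-methyl-3-[(1E)-3-(2-oxo-2,5-dihydrofuran-3-yl)prop-1-en-1-yl]cyclohexane-1-carboxylate | COC(=O)[C@@]1(C)CCC[C@](C=O)(/C=C/CC2=CCOC2=O)[C@H]1CCC#C | intermediate
15 | methyl (1S,4aS,5S,8aR)-4a-formyl-1-methyl-6-methylidene-5-[2-(2-oxo-2,5-dihydrofuran-3-yl)ethyl]decahydronaphthalene-1-carboxylate | C=C1CC[C@@H]2[C@](C=O)(CCC[C@]2(C)C(=O)OC)[C@H]1CCC1=CCOC1=O | target

**Totals and risks**
Total step count: 7. Longest linear sequence: 7 steps (from 1).

Most likely to fail, first: step 7. The C11 alkylpalladium may lose a β-hydrogen from C12 faster than it is reduced, which would give a diene conjugated to the butenolide, or insertion of the hindered alkene next to quaternary C10 may be slower than alkyne oligomerisation. The fallback replaces the organopalladium pathway by a radical chain and sets out from 14. The formyl group, which would intercept a C8 vinyl radical, is first masked as the dimethyl acetal F1 (HC(OMe)3, PPTS, MeOH). Bu3SnH and AIBN (benzene, 80 °C, slow addition) then add a stannyl radical to C17; the C8 vinyl radical should close ring B 6-exo onto C9 and the C11 radical is reduced, giving the C17-stannylated acetal F2. Aqueous HCl in THF removes tin (protodestannylation with the alkene kept exocyclic) and the acetal, and the route is rejoined at 15.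

Second: step 5. The ruthenacycle may form slowly at the neopentyl-type allyl group, so that self-coupling through the silylalkyne or incomplete lactonisation takes over. The fallback uses C–H oxidation and cross-coupling and sets out from 10. Allylic C–H acetoxylation with transposition (Pd(OAc)2, benzoquinone, DMSO–AcOH, 40 °C) should give the linear (E)-allylic acetate F3. The coupling partner 3-(tributylstannyl)furan-2(5H)-one F4 is made from 11 by Pd(PPh3)4-catalysed hydrostannation with Bu3SnH and lactonisation. Stille coupling of F3 with F4 (Pd2(dba)3, AsPh3, LiCl, NMP) returns to the route at 13.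

Third: step 4. Facial selectivity of the [3,3] shift may be poor if ring A reacts through the flipped chair with the C5 arm axial, which would deliver the allyl group cis to the C5 arm. The fallback replaces substrate control by catalyst control and sets out from 6. Aqueous oxalic acid in THF hydrolyses the enol ether to the aldehyde F5 (C10 epimers). Tsuji–Trost α-allylation of this α-branched aldehyde with 7 (Pd(PPh3)4, benzhydrylamine, chiral phosphoric acid TRIP of the matching antipode, toluene, 40 °C) sets C10 through the enamine, and the route is rejoined at 10.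

Further compounds
F1 | step 7 | methyl (1S,2R,3S)-2-(but-3-yn-1-yl)-3-(dimethoxymethyl)-1-methyl-3-[(1E)-3-(2-oxo-2,5-dihydrofuran-3-yl)prop-1-en-1-yl]cyclohexane-1-carboxylate (dimethyl acetal of 14) | COC(=O)[C@@]1(C)CCC[C@](C(OC)OC)(/C=C/CC2=CCOC2=O)[C@H]1CCC#C
F2 | step 7 | dimethyl acetal of 15 carrying a tributylstannyl group on the exocyclic methylene carbon C17 (E/Z mixture) | CCCC[Sn](CCCC)(CCCC)C=C1CC[C@@H]2[C@](C(OC)OC)(CCC[C@]2(C)C(=O)OC)[C@H]1CCC1=CCOC1=O
F3 | step 5 | methyl (1S,2R,3S)-3-[(1E)-3-acetoxyprop-1-en-1-yl]-3-formyl-1-methyl-2-[4-(trimethylsilyl)but-3-yn-1-yl]cyclohexane-1-carboxylate | COC(=O)[C@@]1(C)CCC[C@](C=O)(/C=C/COC(C)=O)[C@H]1CCC#C[Si](C)(C)C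
F4 | step 5 | 3-(tributylstannyl)furan-2(5H)-one | CCCC[Sn](CCCC)(CCCC)C1=CCOC1=O
F5 | step 4 | methyl (1S,2R)-3-formyl-1-methyl-2-[4-(trimethylsilyl)but-3-yn-1-yl]cyclohexane-1-carboxylate (C3 epimers) | COC(=O)[C@@]1(C)CCCC(C=O)[C@H]1CCC#C[Si](C)(C)C
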